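**Plan**

1. Retrosynthesis: the N–H is masked as N-acetyl; the N1–C2 bond of the pyrrole ring is cut and the acetyl carbon is put back into the ring between N1 and C2, widening it to a pyridine N-oxide ring; its C4–Br goes back to a 4-quinolone C=O, and the pyridone ring is cut at N1–C2 and C4–C4a, leaving 3,5-dibromoaniline 1 and ethyl acetoacetate 2.
2. Enabling feature: C2 of the indole is unsubstituted and the bromines on C3, C4 and C6 are the image of C4, C5 and C7 of a quinoline. The C4 bromine can come from a quinolone oxygen and the 5,7-pair from symmetric aniline 1, whose two ortho carbons are equivalent, so no regiochemical choice arises.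
3. Forward: 1 + 2 give enamino ester 3, then quinolone 4 (pyridone ring closes), tribromoquinoline 5 and N-oxide 6. Light expands 6 to benzoxazepine 7 and acid contracts it through 8 and 9 to N-acetylindole 10 (pyrrole ring closes); deacetylation gives target 11.
4. Stereochemistry: the target has no stereocentre; the only ones on the way (in 8 and 9) are transient and disappear when 9 loses water.

Key step: step 5

Remark: the acid stage of step 5 is assumed to be hydrolytic, so water enters and leaves again and the step is overall an isomerization of 6 into 10.

**Route**

Step 1
Reactants: 1 3,5-dibromoaniline; 2 ethyl acetoacetate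
Product: 3 ethyl (Z)-3-[(3,5-dibromophenyl)amino]but-2-enoate
Conditions: 2 (1.2 equiv), TsOH·H2O (5 mol %), cyclohexane, reflux, Dean–Stark
Reagents that add atoms: none
Why: Acid-catalysed condensation of the aniline with the ketone carbonyl of the β-keto ester (enamine stage of the Conrad–Limpach synthesis) should give the hydrogen-bonded Z-enamino ester, with water removal at about 80 °C favouring it over the anilide that would lead to the Knorr product.

Step 2
Reactants: 3 ethyl (Z)-3-[(3,5-dibromophenyl)amino]but-2-enoate
Product: 4 5,7-dibromo-2-methylquinolin-4(1H)-one
Conditions: Ph2O, 250 °C, 20 min (3 added to the hot solvent, EtOH distilled off); cool, hexane, filter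
Reagents that add atoms: none
Why: Conrad–Limpach thermal cyclization, in which the enamino ester loses ethanol and acylates an ortho carbon of the aryl ring; both ortho carbons of the 3,5-dibromophenyl group are equivalent, so only the 5,7-dibromo-4-quinolone can form.

Step 3
Reactants: 4 5,7-dibromo-2-methylquinolin-4(1H)-one
Product: 5 4,5,7-tribromo-2-methylquinoline
Conditions: POBr3 (2 equiv), PhMe, 110 °C; ice, aq NaHCO3
Reagents that add atoms: phosphorus oxybromide (POBr3), O=P(Br)(Br)Br
Why: Deoxybromination of a 4-quinolone, by activation of the quinolone oxygen on phosphorus and addition–elimination of bromide at C4 of the nitrogen-activated ring, is the standard entry to 4-bromoquinolines and leaves aryl bromides and the 2-methyl group alone.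

Step 4
Reactants: 5 4,5,7-tribromo-2-methylquinoline
Product: 6 4,5,7-tribromo-2-methylquinoline 1-oxide
Conditions: mCPBA (1.5 equiv), CHCl3, 0 to 40 °C, amber glassware; aq Na2S2O3, then cold aq NaHCO3
Reagents that add atoms: mCPBA (3-chloroperoxybenzoic acid), O=C(OO)c1cccc(Cl)c1
Why: Electrophilic oxygen transfer from the peracid to the ring nitrogen, the only nucleophilic site of 5, is the usual N-oxidation of halogenated quinolines, and C–Br bonds are inert to the peracid.

Step 5
Reactants: 6 4,5,7-tribromo-2-methylquinoline 1-oxide
Product: 10 1-acetyl-3,4,6-tribromoindole, via 3,1-benzoxazepine 7 (not isolated), via amido aldehyde 8 (not isolated), via N-acetylindolin-2-ol 9 (not isolated)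
Conditions: hν (390 nm LEDs), dry PhMe (0.02 M), N2, 20 °C; then TFA (5 equiv), H2O (2 equiv), 20 °C; aq NaHCO3
Reagents that add atoms: water, O (its oxygen becomes the acetyl oxygen; the former N-oxide oxygen leaves as water)
Why: Light near 390 nm should excite only the N-oxide chromophore, whose singlet state passes the oxygen from N1 by way of C2 onto the C2–C3 bond and then opens that bond in a 6π-electrocyclic ring expansion, so that oxygen lies between the old C2 and C3 in seven-membered 7. Acid and water then cleave the cyclic imidate and enol ether of 7 at the old C2, freeing acetanilide 8 with the old C3 as an aldehyde carbon; the amide nitrogen adds to that carbon in a 5-exo-trig closure (new N–C bond, pyrrole ring) to give hemiaminal 9, and loss of water through an N-acyliminium ion aromatizes it to 10, the old C2 staying outside the ring as the acetyl carbon. The closest known reaction type is the photorearrangement of 2-substituted quinoline N-oxides to 3,1-benzoxazepines followed by their acid-promoted contraction to N-acylindoles, a net deletion of one ring carbon that tolerates ring halogens. No stereocentre needs control, since those of 8 and 9 vanish on dehydration, and the regiochemistry is fixed because a substrate already holding all three bromines is merely isomerized (the peri C4/C5 pair of 6 becomes the C3/C4 pair of 10, with relief of peri strain in 7). The light stage must favour benzoxazepine formation over 2-quinolone formation, deoxygenation and C–Br homolysis, which the 2-methyl group (no hydrogen on C2 to shift), dry non-polar toluene and a wavelength at which the aryl bromide chromophores and 7 should be transparent are meant to secure. In the acid stage 9 must lose water and not HBr, which the far easier ionization at the N,O-acetal carbon than at the electron-poor benzylic C–Br carbon should ensure.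

Step 6
Reactants: 10 1-acetyl-3,4,6-tribromoindole
Product: 11 3,4,6-tribromoindole
Conditions: K2CO3 (0.5 equiv), MeOH/THF, 0 °C to rt, dark; neutral work-up
Reagents that add atoms: none
Why: Base-catalysed methanolysis of an N-acylindole, an activated amide whose tribromoindolide is a good leaving group, should remove the acetyl group at or below room temperature without touching the C–Br bonds.

**Compound list**

1 | 3,5-dibromoaniline | Nc1cc(Br)cc(Br)c1 | starting material
2 | ethyl acetoacetate (ethyl 3-oxobutanoate) | CCOC(=O)CC(C)=O | starting material
3 | ethyl (Z)-3-[(3,5-dibromophenyl)amino]but-2-enoate | CCOC(=O)/C=C(/C)Nc1cc(Br)cc(Br)c1 | intermediate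
4 | 5,7-dibromo-2-methylquinolin-4(1H)-one | Cc1cc(=O)c2c(Br)cc(Br)cc2[nH]1 | intermediate
5 | 4,5,7-tribromo-2-methylquinoline | Cc1cc(Br)c2c(Br)cc(Br)cc2n1 | intermediate
6 | 4,5,7-tribromo-2-methylquinoline 1-oxide | Cc1cc(Br)c2c(Br)cc(Br)cc2[n+]1[O-] | intermediate
7 | 5,6,8-tribromo-2-methyl-3,1-benzoxazepine | CC1=Nc2cc(Br)cc(Br)c2C(Br)=CO1 | intermediate (not isolated)
8 | N-[3,5-dibromo-2-(1-bromo-2-oxoethyl)phenyl]acetamide, racemic | CC(=O)Nc1cc(Br)cc(Br)c1C(Br)C=O | intermediate (not isolated)
9 | 1-acetyl-3,4,6-tribromo-2,3-dihydro-1H-indol-2-ol, racemic, both diastereomers | CC(=O)N1C(O)C(Br)c2c(Br)cc(Br)cc21 | intermediate (not isolated)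
10 | 1-acetyl-3,4,6-tribromoindole | CC(=O)n1cc(Br)c2c(Br)cc(Br)cc21 | intermediate
11 | 3,4,6-tribromoindole | Brc1cc(Br)c2c(Br)c[nH]c2c1 | target

**Step count**

Total steps: 6. Longest linear sequence: 6 steps, from 1 to 11.

**Steps most likely to fail**

Step 5. The three bromines may speed intersystem crossing, so that the excited N-oxide merely loses its oxygen. The C4–Br bond, conjugated with the excited chromophore, may break homolytically. In the acid stage HBr may be lost in place of water. The fallback keeps the ring contraction but leaves C4 free and brominates the indole last; it sets out from 1 and comes back to the route at 11.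
- A Doebner–Miller reaction of 1 with crotonaldehyde (aq HCl/PhMe, reflux, p-chloranil as oxidant) should give 5,7-dibromo-2-methylquinoline F1, again a single isomer by symmetry.
- mCPBA should oxidize it to 5,7-dibromo-2-methylquinoline 1-oxide F2.
- The same irradiation and acid treatment should carry F2 through 6,8-dibromo-2-methyl-3,1-benzoxazepine F3, N-[3,5-dibromo-2-(2-oxoethyl)phenyl]acetamide F4 and 1-acetyl-4,6-dibromoindolin-2-ol F5 to 1-acetyl-4,6-dibromoindole F6. This substrate carries halogen only on the benzo ring.
- K2CO3 in MeOH should free 4,6-dibromoindole F7, and NBS in DMF at 0 °C in the dark should brominate its C3 position to give 11.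

Step 4. Oxygen transfer may be sluggish to a nitrogen deactivated by three bromines and shielded by the 2-methyl group. Once the N-oxide forms, the activated C4 bromide may be displaced by carboxylate or water. The fallback puts the oxygen on nitrogen before the C4 bromine exists; it sets out from 1 and comes back at 6.
- 5,7-Dibromo-2-methylquinoline F1 and 5,7-dibromo-2-methylquinoline 1-oxide F2 are made as above.
- Mixed acid (HNO3/H2SO4, about 70 °C) should nitrate F2 at C4, the position the N-oxide directs to, giving 5,7-dibromo-2-methyl-4-nitroquinoline 1-oxide F8.
- Acetyl bromide should exchange the nitro group for bromide by addition–elimination, giving 6.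

Step 3. Deoxybromination may stay incomplete because bromide must enter C4 beside the peri bromine at C5, with decomposition at the temperature this needs and hydrolysis back to 4 on work-up. The fallback sets out from 4 and comes back at 5.
- POCl3 at reflux should give 5,7-dibromo-4-chloro-2-methylquinoline F9.
- Halogen exchange with bromotrimethylsilane in propionitrile at reflux (acid-activated addition–elimination at C4, driven by loss of the volatile chlorosilane) should turn F9 into 5.

**Further compounds**

F1 | step 5 | 5,7-dibromo-2-methylquinoline | Cc1ccc2c(Br)cc(Br)cc2n1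
F2 | step 5 | 5,7-dibromo-2-methylquinoline 1-oxide | Cc1ccc2c(Br)cc(Br)cc2[n+]1[O-]
F3 | step 5 | 6,8-dibromo-2-methyl-3,1-benzoxazepine | CC1=Nc2cc(Br)cc(Br)c2C=CO1
F4 | step 5 | N-[3,5-dibromo-2-(2-oxoethyl)phenyl]acetamide | CC(=O)Nc1cc(Br)cc(Br)c1CC=O
F5 | step 5 | 1-acetyl-4,6-dibromo-2,3-dihydro-1H-indol-2-ol, racemic | CC(=O)N1C(O)Cc2c(Br)cc(Br)cc21
F6 | step 5 | 1-acetyl-4,6-dibromoindole | CC(=O)n1ccc2c(Br)cc(Br)cc21
F7 | step 5 | 4,6-dibromoindole | Brc1cc(Br)c2cc[nH]c2c1
F8 | step 4 | 5,7-dibromo-2-methyl-4-nitroquinoline 1-oxide | Cc1cc([N+](=O)[O-])c2c(Br)cc(Br)cc2[n+]1[O-]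
F9 | step 3 | 5,7-dibromo-4-chloro-2-methylquinoline | Cc1cc(Cl)c2c(Br)cc(Br)cc2n1
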